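## Retrosynthetic overview
1. Target 13 ⇒ ring A phenol 10 + CH2O + ring B enol 5. The methylene bridge is made last, by Mannich reaction, o-quinone methide formation and Michael addition.
2. Ring B 5 ⇒ linear tetraketide ester 4 that already carries C2-Me and C6-prenyl. An enantioselective C6→C1 Claisen closure forms the ring, stops short of aromatisation and creates the acyl/prenyl quaternary stereocentre in one event.
3. 4 ⇒ methyl 2-methylacetoacetate 1, by polyanion chain growth (acetyl, then prenyl, then isobutyryl).
4. Ring A 10 ⇒ tetraketide lactone 7 ⇒ triacetic acid lactone 6. This uses the Mg(OMe)2 pyrone→phloroglucinol Claisen closure, with C-prenylation in the same flask.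
5. Ring order: ring B (step 3) and ring A (step 5) are closed independently, each from a linear tetraketide, and are joined in step 6.

Assumption: the facial sense of step 3 must be found by experiment. The pseudo-enantiomeric cinchonine- and cinchonidine-derived salts are equally cheap, and the one that gives (R)-5 is used.

## Route

Step 1
Reactants: 1 methyl 2-methyl-3-oxobutanoate
Product: 2 methyl 2-methyl-3,5-dioxohexanoate
Conditions: LDA (2.2 equiv), THF, −78 → 0 °C; MeCON(OMe)Me (1.0 equiv), −78 → 0 °C; 1 M HCl
Reagents that add atoms: N-methoxy-N-methylacetamide, CC(=O)N(C)OC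
Why: The Weiler-type β-keto ester dianion reacts only at its terminal γ-carbanion, and the Weinreb amide holds a chelated tetrahedral adduct until the quench, so one clean γ-acylation (crossed Claisen-type acylation) results; C2 is a labile centre of no consequence.

Step 2
Reactants: 2 methyl 2-methyl-3,5-dioxohexanoate
Product: 4 methyl 2,8-dimethyl-6-(3-methylbut-2-en-1-yl)-3,5,7-trioxononanoate (tautomer/diastereomer mixture), via prenylated diketo ester 3 (not isolated)
Conditions: LDA (3.2 equiv), THF, −78 → 0 °C; prenyl bromide (1.0 equiv), −78 → −20 °C; LDA (1.2 equiv), −78 → −20 °C; i-PrCON(OMe)Me (1.2 equiv), −78 → 0 °C; cold 1 M HCl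
Reagents that add atoms: prenyl bromide (1-bromo-3-methylbut-2-ene), CC(C)=CCBr; N-methoxy-N-methylisobutyramide, CC(C)C(=O)N(C)OC
Why: In Harris-type polyanion chemistry only the last-formed, least stabilised carbanion (C6) reacts, so the SN2 prenylation and, after re-deprotonation of the same carbon, the Weinreb acylation both land on C6 and give the linear tetraketide with C2-Me and C6-prenyl in place; C2 and C6 are labile and are not controlled here.

Step 3
Reactants: 4 methyl 2,8-dimethyl-6-(3-methylbut-2-en-1-yl)-3,5,7-trioxononanoate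
Product: 5 (4R)-3,5-dihydroxy-2-methyl-4-(2-methylpropanoyl)-4-(3-methylbut-2-en-1-yl)cyclohexa-2,5-dien-1-one
Conditions: N-(9-anthracenylmethyl)cinchoninium or -cinchonidinium chloride (10 mol %, pseudo-enantiomer chosen for the 4R configuration of 5), CsOH·H2O (3 equiv), 4 Å MS, PhMe/CH2Cl2 7:3, −40 → −20 °C; cold 1 M HCl
Reagents that add atoms: none
Why: Proposed new method: solid–liquid phase-transfer CsOH takes 4 to its C4,C6-dienolate, whose C6 adds to the C1 ester in the C6→C1 Claisen (Dieckmann-type, 6-exo-trig) mode of a type III polyketide synthase; methoxide leaves, and the trione cannot aromatise because C6 carries prenyl and cannot take the rival C2→C7 aldol/aromatisation path because C2 carries methyl, so it is trapped at once as its vinylogous carboxylate, which makes the closure irreversible and fixes the quaternary centre in the bond-forming event; the chosen cinchona cation sits as a contact ion pair on the U-shaped O5/O7 dienolate, its anthracenylmethyl wall closing one face and its free 9-OH hydrogen-bonding the C1 carbonyl like an oxyanion hole, so the ester arm folds over one enantiotopic face of C6 to give (R)-5; the closest known reaction types are the base-induced Claisen cyclisation of 3,5,7-triketo esters to acylphloroglucinols, cinchona-PTC quaternary-centre formation on 2-substituted 1,3-dicarbonyl enolates, and the cinchona-PTC enantioselective alkylative dearomatisation of acylphloroglucinol anions.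

Step 4
Reactants: 6 4-hydroxy-6-methyl-2H-pyran-2-one (triacetic acid lactone)
Product: 7 4-hydroxy-6-(3-methyl-2-oxobutyl)-2H-pyran-2-one
Conditions: LDA (2.3 equiv), THF/DMPU, −78 → −20 °C; i-PrCON(OMe)Me (1.1 equiv), −78 → 0 °C; 1 M HCl
Reagents that add atoms: N-methoxy-N-methylisobutyramide, CC(C)C(=O)N(C)OC
Why: The pyronate/6-CH2 dianion of the lactone reacts only at the exocyclic carbanion, so Weinreb acylation gives the tetraketide in its lactone-masked form; no stereocentre is formed.

Step 5
Reactants: 7 4-hydroxy-6-(3-methyl-2-oxobutyl)-2H-pyran-2-one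
Product: 10 2-methyl-1-[2,4,6-trihydroxy-3-(3-methylbut-2-en-1-yl)phenyl]propan-1-one, via triketo ester 8 (not isolated), via phlorisobutyrophenone 9 (not isolated)
Conditions: Mg(OMe)2 (4 equiv), MeOH, reflux; then 0 °C, prenyl bromide (0.95 equiv); 1 M HCl
Reagents that add atoms: prenyl bromide (1-bromo-3-methylbut-2-ene), CC(C)=CCBr
Why: In this pyrone-to-phloroglucinol conversion methoxide opens the lactone and Mg2+ chelates the β-polyketo chain and steers it into the C6→C1 Claisen cyclisation and aromatisation (the hindered i-Pr ketone disfavours the aldol mode); the magnesium phloroglucinolate is then C-alkylated in methanol by a slight deficit of prenyl bromide (Riedl-type phenolate C-prenylation, positions 3 and 5 being equivalent); no stereocentre is formed.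

Step 6
Reactants: 10 2-methyl-1-[2,4,6-trihydroxy-3-(3-methylbut-2-en-1-yl)phenyl]propan-1-one; 5 (4R)-3,5-dihydroxy-2-methyl-4-(2-methylpropanoyl)-4-(3-methylbut-2-en-1-yl)cyclohexa-2,5-dien-1-one
Product: 13 (4S)-3,5-dihydroxy-2-methyl-4-(2-methylpropanoyl)-4-(3-methylbut-2-en-1-yl)-6-{[2,4,6-trihydroxy-3-(2-methylpropanoyl)-5-(3-methylbut-2-en-1-yl)phenyl]methyl}cyclohexa-2,5-dien-1-one (CNP0191741.1), via Mannich base 11 (not isolated), via o-quinone methide 12 (not isolated)
Conditions: 10, 37 % aq. CH2O (1.0 equiv), 40 % aq. Me2NH (1.0 equiv), EtOH, 0 °C → rt; then 5 (1.0 equiv), 45 °C; aq. citric acid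
Reagents that add atoms: formaldehyde, C=O
Why: The Mannich reaction fills the only free aromatic CH of 10 completely before 5 is added, the acidic enol 5 then protonates the amine so that Me2NH leaves to give the o-quinone methide, and the only enolic CH of 5 adds to it (Michael addition), which enforces the cross-coupled methylene bridge; the non-enolisable quaternary centre is untouched, and its descriptor changes from R to S only because the CH2Ar arm now outranks the methyl arm.

## Compound list
1 | methyl 2-methyl-3-oxobutanoate | COC(=O)C(C)C(C)=O | starting material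
2 | methyl 2-methyl-3,5-dioxohexanoate | COC(=O)C(C)C(=O)CC(C)=O | intermediate
3 | methyl 2,9-dimethyl-3,5-dioxodec-8-enoate | COC(=O)C(C)C(=O)CC(=O)CCC=C(C)C | intermediate
4 | methyl 2,8-dimethyl-6-(3-methylbut-2-en-1-yl)-3,5,7-trioxononanoate | COC(=O)C(C)C(=O)CC(=O)C(CC=C(C)C)C(=O)C(C)C | intermediate
5 | (4R)-3,5-dihydroxy-2-methyl-4-(2-methylpropanoyl)-4-(3-methylbut-2-en-1-yl)cyclohexa-2,5-dien-1-one | O=C1C=C(O)[C@@](CC=C(C)C)(C(=O)C(C)C)C(O)=C1C | intermediate
6 | 4-hydroxy-6-methyl-2H-pyran-2-one | Cc1cc(O)cc(=O)o1 | starting material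
7 | 4-hydroxy-6-(3-methyl-2-oxobutyl)-2H-pyran-2-one | CC(C)C(=O)Cc1cc(O)cc(=O)o1 | intermediate
8 | methyl 8-methyl-3,5,7-trioxononanoate (as Mg chelate) | COC(=O)CC(=O)CC(=O)CC(=O)C(C)C | intermediate
9 | 2-methyl-1-(2,4,6-trihydroxyphenyl)propan-1-one (phlorisobutyrophenone) | CC(C)C(=O)c1c(O)cc(O)cc1O | intermediate
10 | 2-methyl-1-[2,4,6-trihydroxy-3-(3-methylbut-2-en-1-yl)phenyl]propan-1-one | CC(C)=CCc1c(O)cc(O)c(C(=O)C(C)C)c1O | intermediate
11 | 1-{3-[(dimethylamino)methyl]-2,4,6-trihydroxy-5-(3-methylbut-2-en-1-yl)phenyl}-2-methylpropan-1-one | CC(C)=CCc1c(O)c(CN(C)C)c(O)c(C(=O)C(C)C)c1O | intermediate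
12 | 3,5-dihydroxy-6-methylidene-4-(2-methylpropanoyl)-2-(3-methylbut-2-en-1-yl)cyclohexa-2,4-dien-1-one | C=C1C(=O)C(CC=C(C)C)=C(O)C(C(=O)C(C)C)=C1O | intermediate
13 | (4S)-3,5-dihydroxy-2-methyl-4-(2-methylpropanoyl)-4-(3-methylbut-2-en-1-yl)-6-{[2,4,6-trihydroxy-3-(2-methylpropanoyl)-5-(3-methylbut-2-en-1-yl)phenyl]methyl}cyclohexa-2,5-dien-1-one | CC(C)=CCc1c(O)c(CC2=C(O)[C@@](CC=C(C)C)(C(=O)C(C)C)C(O)=C(C)C2=O)c(O)c(C(=O)C(C)C)c1O | target

## Step count and risks
Total step count: 6. Longest linear sequence: 4 (1 → 2 → 4 → 5 → 13).

**Step 3.**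
- Risk: the level and sense of enantioselectivity are unknown. Closure at a fully substituted carbon may be slow. Lactonisation through O5 may compete.
- Fallback, from 4 back to 5: 4 is closed without chiral control by Mg(OMe)2 in refluxing methanol. Lactone formation is reversible there, and the chelated chain funnels into the carbocycle, giving the racemic dienone F1.
- F1 is a vinylogous acid (pKa about 5) and is resolved classically with 1-phenylethylamine of the required handedness in EtOAc/i-PrOH.
- The less soluble salt F2 is recrystallised to constant rotation, while the diastereomeric salt F3 stays in the mother liquor. One trial crystallisation settles the choice of amine.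
- Cold aqueous citric acid releases 5.

**Step 2.**
- Risk: acylation of the hindered secondary C6 carbanion by a hindered Weinreb amide may stall. Proton exchange may also blur the one-flask sequence.
- Fallback, from 3 back to 4: 3 is isolated after the alkylation stage. The direct acylation is replaced by an aldol addition followed by oxidation.
- The trianion of 3 (LDA, 3.1 equiv) adds to the far more reactive isobutyraldehyde at −78 °C to give the aldol F4.
- Dess–Martin periodinane buffered with NaHCO3 oxidises the carbinol to the C7 ketone, which is 4.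

**Step 6.**
- Risk: the methylene bridge may scramble to homodimers under amine base. The amine may also attack the triacylmethane centre.
- Fallback, from 10 (with 5) back to 13: the o-quinone methide route is replaced by a reductive alkylation.
- 10 is formylated at its free position (POCl3/DMF, EtOAc, 0 °C, NaOAc hydrolysis) to the aldehyde F5.
- F5, 5, Hantzsch ester and catalytic L-proline in CH2Cl2/EtOH condense (Knoevenagel) to the arylidene trione F6. F6 is reduced in situ by conjugate hydride transfer to 13.
- No formaldehyde or free secondary amine is present, and the CH2 link is formed irreversibly.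

## Further compounds
F1 | step 3 | rac-3,5-dihydroxy-2-methyl-4-(2-methylpropanoyl)-4-(3-methylbut-2-en-1-yl)cyclohexa-2,5-dien-1-one | O=C1C=C(O)C(CC=C(C)C)(C(=O)C(C)C)C(O)=C1C
F2 | step 3 | 1-phenylethylammonium salt of 5 (amine drawn without its configuration, here and in F3) | O=C1C=C(O)[C@@](CC=C(C)C)(C(=O)C(C)C)C(O)=C1C.CC(N)c1ccccc1
F3 | step 3 | 1-phenylethylammonium salt of ent-5 | O=C1C=C(O)[C@](CC=C(C)C)(C(=O)C(C)C)C(O)=C1C.CC(N)c1ccccc1
F4 | step 2 | methyl 7-hydroxy-2,8-dimethyl-6-(3-methylbut-2-en-1-yl)-3,5-dioxononanoate | COC(=O)C(C)C(=O)CC(=O)C(CC=C(C)C)C(O)C(C)C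
F5 | step 6 | 2,4,6-trihydroxy-3-(2-methylpropanoyl)-5-(3-methylbut-2-en-1-yl)benzaldehyde | CC(C)=CCc1c(O)c(C=O)c(O)c(C(=O)C(C)C)c1O
F6 | step 6 | Knoevenagel arylidene trione from F5 and 5 | CC(C)=CCc1c(O)c(C=C2C(=O)C(C)=C(O)[C@](CC=C(C)C)(C(=O)C(C)C)C2=O)c(O)c(C(=O)C(C)C)c1O
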